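**Retrosynthetic overview**
1. The target comes from a bis-MOM 3-aryl-3-hydroxychroman-4-one. One acid treatment removes water to give C2=C3 of the pyranone and cleaves the MOM groups to free the phenols.
2. Key disconnection C3–C4: a carbene turns the A-ring formyl carbon into an acyl anion (Breslow enaminol), which attacks the B-ring ketone carbon. Two carbonyl (acceptor) carbons are joined, and the precursor is a keto-aldehyde aryl ether.
3. O1–C2: Williamson ether between the less hindered ortho-OH of the A-ring aldehyde and a phenacyl bromide. This O-alkylation, not a cyclisation, decides 6- versus 8-substitution.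
4. C6–C1′: C-allylation of symmetric 4-O-MOM-phloroglucinaldehyde with (E)-4-chloro-2-methylbut-2-en-1-ol. The E geometry comes from SN2′ opening of isoprene monoxide.
5. Ring order: rings A and B are bought. Ring C (the pyranone) is the only ring formed, and it is closed in the last step.

Assumption: the target has no stereocentre and its only stereo-element is the E double bond of the side chain, so "single enantiomer" is read as the single E isomer.

**Step 1**
Reactants: 1 2-methyl-2-vinyloxirane (isoprene monoxide, racemic)
Product: 2 (2E)-4-chloro-2-methylbut-2-en-1-ol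
Conditions: TiCl4 (1.1 equiv), CH2Cl2, −85 °C, 1.5 h; 1 M aq HCl quench
Reagents that add atoms: titanium(IV) chloride, Cl[Ti](Cl)(Cl)Cl
Why: In this Lewis-acid-promoted SN2′ opening of a vinyl epoxide, TiCl4 binds the epoxide oxygen and delivers chloride to the vinyl terminus through the s-trans conformer, which places CH2O[Ti] trans to the new CH2Cl and so sets the E-trisubstituted alkene that is carried unchanged to the target, while the racemic epoxide centre disappears.

**Step 2**
Reactants: 3 2,4,6-trihydroxybenzaldehyde
Product: 4 2,6-dihydroxy-4-(methoxymethoxy)benzaldehyde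
Conditions: MOMCl (1.0 equiv), K2CO3 (1.0 equiv), acetone, 0 °C to rt
Reagents that add atoms: chloromethyl methyl ether (MOMCl), COCCl
Why: This Williamson-type O-alkylation with one equivalent of weak base takes the para-OH, which is the most acidic hydroxyl and the only one not hydrogen-bonded to the formyl group, and it leaves a symmetric diol in which C3 and C5 are equivalent.

**Step 3**
Reactants: 4 2,6-dihydroxy-4-(methoxymethoxy)benzaldehyde, 2 (2E)-4-chloro-2-methylbut-2-en-1-ol
Product: 5 2,6-dihydroxy-3-[(2E)-4-hydroxy-3-methylbut-2-en-1-yl]-4-(methoxymethoxy)benzaldehyde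
Conditions: 4 (1.5 equiv, excess recovered), KOH (1 equiv per 4), H2O–MeOH 4:1, 0 °C to rt, 24 h
Reagents that add atoms: none
Why: This is C-allylation of a phloroglucinol-type phenoxide in protic medium, where hydrogen bonding shields the oxygens, and it proceeds by direct SN2 at the primary allylic chloride, so there is no regiochemical choice on the symmetric ring, the E-alkene is untouched, and no free hydroxide is present to act on the alcohol of 2.

**Step 4**
Reactants: 6 2-bromo-1-(4-hydroxyphenyl)ethan-1-one
Product: 7 2-bromo-1-[4-(methoxymethoxy)phenyl]ethan-1-one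
Conditions: CH2(OMe)2 (10 equiv), TsOH·H2O (5 mol%), CH2Cl2, reflux through 4 Å MS (Soxhlet)
Reagents that add atoms: dimethoxymethane, COCOC
Why: Acid-catalysed acetal exchange (transacetalisation), driven by trapping methanol on the sieves, masks the phenol without any base, which would make the bromoketone alkylate its own phenoxide.

**Step 5**
Reactants: 5 2,6-dihydroxy-3-[(2E)-4-hydroxy-3-methylbut-2-en-1-yl]-4-(methoxymethoxy)benzaldehyde, 7 2-bromo-1-[4-(methoxymethoxy)phenyl]ethan-1-one
Product: 8 2-hydroxy-3-[(2E)-4-hydroxy-3-methylbut-2-en-1-yl]-4-(methoxymethoxy)-6-{2-[4-(methoxymethoxy)phenyl]-2-oxoethoxy}benzaldehyde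
Conditions: K2CO3 (1.05 equiv), acetone, 0 °C to rt, 6 h
Reagents that add atoms: none
Why: In this Williamson ether synthesis on a very reactive α-bromoketone, the C6-OH (next to H) is more acidic and far less hindered than the C2-OH, which is wedged between side chain and CHO and locked in the chelate to the formyl oxygen, so the future O1–C2 bond is placed to leave the side chain at C6 rather than C8, and the mild base at or below rt avoids the Rap–Stoermer aldol to a 2-aroylbenzofuran.

**Step 6**
Reactants: 8 2-hydroxy-3-[(2E)-4-hydroxy-3-methylbut-2-en-1-yl]-4-(methoxymethoxy)-6-{2-[4-(methoxymethoxy)phenyl]-2-oxoethoxy}benzaldehyde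
Product: 10 5,7-dihydroxy-3-(4-hydroxyphenyl)-6-[(2E)-4-hydroxy-3-methylbut-2-en-1-yl]-4H-chromen-4-one (target), via 3-hydroxyisoflavanone 9 (not isolated)
Conditions: 2-(C6F5)-6,7-dihydro-5H-pyrrolo[2,1-c][1,2,4]triazol-2-ium BF4 (20 mol%), Et3N (20 mol%), THF (0.05 M), 40 °C, Ar; then 1.25 M HCl in MeOH, 40 °C
Reagents that add atoms: none
Why: In this intramolecular crossed aldehyde–ketone benzoin reaction the carbene adds to the CHO (activated by the chelated 2-OH) and a proton shift gives the Breslow enaminol, an acyl anion equivalent whose former carbonyl carbon (C4) attacks the ketone carbonyl carbon (C3) in a 6-exo closure that joins two acceptor carbons; the C3 carbinol centre forms as a racemate and is erased when methanolic HCl ionises the tertiary p-oxybenzylic alcohol (E1 dehydration, loss of H-2) to the aromatic 4-pyranone and cleaves both MOM acetals, leaving the E-alkene and the primary allylic alcohol in place.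

**Compound list**
1 | 2-methyl-2-vinyloxirane (isoprene monoxide, racemic) | C=CC1(C)CO1 | starting material
2 | (2E)-4-chloro-2-methylbut-2-en-1-ol | ClC/C=C(\C)CO | intermediate
3 | 2,4,6-trihydroxybenzaldehyde | O=Cc1c(O)cc(O)cc1O | starting material
4 | 2,6-dihydroxy-4-(methoxymethoxy)benzaldehyde | O=Cc1c(O)cc(OCOC)cc1O | intermediate
5 | 2,6-dihydroxy-3-[(2E)-4-hydroxy-3-methylbut-2-en-1-yl]-4-(methoxymethoxy)benzaldehyde | O=Cc1c(O)cc(OCOC)c(C/C=C(\C)CO)c1O | intermediate
6 | 2-bromo-1-(4-hydroxyphenyl)ethan-1-one | O=C(CBr)c1ccc(O)cc1 | starting material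
7 | 2-bromo-1-[4-(methoxymethoxy)phenyl]ethan-1-one | O=C(CBr)c1ccc(OCOC)cc1 | intermediate
8 | 2-hydroxy-3-[(2E)-4-hydroxy-3-methylbut-2-en-1-yl]-4-(methoxymethoxy)-6-{2-[4-(methoxymethoxy)phenyl]-2-oxoethoxy}benzaldehyde | O=Cc1c(OCC(=O)c2ccc(OCOC)cc2)cc(OCOC)c(C/C=C(\C)CO)c1O | intermediate
9 | 3,5-dihydroxy-6-[(2E)-4-hydroxy-3-methylbut-2-en-1-yl]-7-(methoxymethoxy)-3-[4-(methoxymethoxy)phenyl]-2,3-dihydro-4H-chromen-4-one (racemic at C3, not isolated) | O=C1c2c(O)c(C/C=C(\C)CO)c(OCOC)cc2OCC1(O)c1ccc(OCOC)cc1 | intermediate
10 | 5,7-dihydroxy-3-(4-hydroxyphenyl)-6-[(2E)-4-hydroxy-3-methylbut-2-en-1-yl]-4H-chromen-4-one | C/C(=C\Cc1c(O)cc2occ(-c3ccc(O)cc3)c(=O)c2c1O)CO | target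

**Step count**
- Total steps: 6.
- Longest linear sequence: 4 (3 → 4 → 5 → 8 → 10, steps 2, 3, 5 and 6).
- The branch 1 → 2 joins at step 3 and is equally long. The branch 6 → 7 joins at step 5.

**The three steps most likely to fail**

**Step 6.** Four things can go wrong. The aldehyde is electron-rich and flanked by two oxygen substituents. The free phenol buffers the carbene. The aldol to the benzofuran competes. The acid finish could touch the allylic alcohol. The fallback sets out from 8 and gives up the protecting-group-free closure for a fully masked substrate. MOMCl and i-Pr2NEt in refluxing CH2Cl2 cap the chelated phenol and the allylic alcohol to give the fully capped keto-aldehyde F1. This compound has no acidic proton, so it can be closed with a full carbene loading, using the small 3-benzyl-5-(2-hydroxyethyl)-4-methylthiazolium chloride with DBU in t-BuOH. The capped 3-hydroxyisoflavanone F2 is isolated and purified. Methanolic HCl then dehydrates it and removes all four MOM groups, which brings the fallback back to the route at 10.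

**Step 5.** The risk is O6 versus O2 alkylation, which decides whether the 6- or the 8-substituted isoflavone forms. The fallback builds the ring first and adds the chain last.
- It sets out from the symmetric diol 4 and from 7. Under the step 5 conditions these can give only one ether, the chain-free keto-aldehyde F3.
- The same carbene closure gives the chain-free 3-hydroxyisoflavanone F4.
- Catalytic TsOH in toluene over 4 Å sieves dehydrates it with the MOM groups kept, giving 7,4′-di-O-MOM-genistein F5.
- The free chelated 5-OH directs iodination (BnMe3N·ICl2, CaCO3, CH2Cl2–MeOH) to the ortho carbon C6, giving the 6-iodide F6.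
- Coupling with 1 follows (Pd(OAc)2, HCO2Na, n-Bu4NCl, DMF, 60 °C). Arylpalladation of the vinyl group and β-oxygen elimination open the epoxide, giving the 7,4′-di-O-MOM target F7. The E isomer is the major product and the Z isomer is removed by chromatography.
- HCl in MeOH brings the fallback back to the route at 10.

**Step 3.** The risks are C- versus O-alkylation and double alkylation, so the yield is expected to be modest. The fallback replaces the phenoxide SN2 reaction by π-allylpalladium chemistry. It sets out from 4 and directly from epoxide 1, skipping 2. Pd(PPh3)4 (5 mol%) in THF at rt ionises the vinyl epoxide. The alkoxide set free deprotonates 4, and the soft ring carbon attacks the unsubstituted allyl terminus (Tsuji–Trost 1,4-addition under neutral conditions). Any O-allyl ether re-ionises and funnels to the C-allyl product. This comes back to the route at 5 and makes no compound outside the list (F0). The cost is that the E geometry is then set less cleanly, and the minor Z isomer must be separated.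

**Further compounds**
F1 | step 6 | 2,4-bis(methoxymethoxy)-3-[(2E)-4-(methoxymethoxy)-3-methylbut-2-en-1-yl]-6-{2-[4-(methoxymethoxy)phenyl]-2-oxoethoxy}benzaldehyde | O=Cc1c(OCC(=O)c2ccc(OCOC)cc2)cc(OCOC)c(C/C=C(\C)COCOC)c1OCOC
F2 | step 6 | 3-hydroxy-5,7-bis(methoxymethoxy)-6-[(2E)-4-(methoxymethoxy)-3-methylbut-2-en-1-yl]-3-[4-(methoxymethoxy)phenyl]-2,3-dihydro-4H-chromen-4-one (racemic) | O=C1c2c(OCOC)c(C/C=C(\C)COCOC)c(OCOC)cc2OCC1(O)c1ccc(OCOC)cc1
F3 | step 5 | 2-hydroxy-4-(methoxymethoxy)-6-{2-[4-(methoxymethoxy)phenyl]-2-oxoethoxy}benzaldehyde | O=Cc1c(O)cc(OCOC)cc1OCC(=O)c1ccc(OCOC)cc1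
F4 | step 5 | 3,5-dihydroxy-7-(methoxymethoxy)-3-[4-(methoxymethoxy)phenyl]-2,3-dihydro-4H-chromen-4-one (racemic) | O=C1c2c(O)cc(OCOC)cc2OCC1(O)c1ccc(OCOC)cc1
F5 | step 5 | 5-hydroxy-7-(methoxymethoxy)-3-[4-(methoxymethoxy)phenyl]-4H-chromen-4-one | O=c1c(-c2ccc(OCOC)cc2)coc2cc(OCOC)cc(O)c12
F6 | step 5 | 5-hydroxy-6-iodo-7-(methoxymethoxy)-3-[4-(methoxymethoxy)phenyl]-4H-chromen-4-one | O=c1c(-c2ccc(OCOC)cc2)coc2cc(OCOC)c(I)c(O)c12
F7 | step 5 | 5-hydroxy-6-[(2E)-4-hydroxy-3-methylbut-2-en-1-yl]-7-(methoxymethoxy)-3-[4-(methoxymethoxy)phenyl]-4H-chromen-4-one | O=c1c(-c2ccc(OCOC)cc2)coc2cc(OCOC)c(C/C=C(\C)CO)c(O)c12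
F0 | step 3 | none | none
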